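The cyclopentene ring (C1 bearing CH2OAc, C2 bearing CHO, stereocentre C3, then C4H2–C5H2) has one bare edge, C4–C5, which is read as ethylene. A Pauson–Khand reaction of propargyl alcohol, ethylene and CO forms C3–C4, C5–C1 and C1–C2 in one operation. Its precursors are three small achiral molecules, and C1 arrives as a ketone. Oxidation gives a 2-formyl enone. Its oxadiene takes up a Z-enol ether of the side chain in an asymmetric hetero-Diels–Alder reaction that sets C3 and C1' and masks both aldehydes in a temporary dihydropyran. Hydroxymethylation of C1, acetylation and acid-induced 1,3-transposition unzip it to the target.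

Key step: step 1

Remark on numbering: ring atoms C1–C5 as above and C1' for the side-chain CH(CHO). In the bicyclic intermediates (cyclopenta[c]pyran numbering) C7 = C1, C7a = C2, C4a = C3, C4 = C1', C1 = the formyl carbon on C2, and C3 = the formyl carbon on C1'.

The ligand of step 4 is used as the enantiomer that leaves the Re face of C3 open. Both enantiomers are equally available.

Step 1
Reactants: 1 prop-2-yn-1-ol; 2 ethylene
Product: 4 2-(hydroxymethyl)cyclopent-2-en-1-one, via hexacarbonyldicobalt alkyne complex 3 (not isolated)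
Conditions: Co2(CO)8 (1.05 equiv), toluene, rt; then ethylene (6 bar), N-methylmorpholine N-oxide (6 equiv), 4 Å MS, rt
Reagents that add atoms: carbon monoxide [C-]#[O+], delivered by Co2(CO)8 O=C=[Co](=C=O)(=C=O)(=C=O)[Co](=C=O)(=C=O)(=C=O)=C=O
Why: Propargyl alcohol replaces two CO ligands of Co2(CO)8 to give the C2Co2 tetrahedrane 3; the N-oxide oxidises one CO ligand to CO2, ethylene takes the free site and inserts into the Co–C bond of the unsubstituted alkyne carbon (C3–C4 bond), CO migrates into the new Co–CH2 bond (C5–C1 bond), and reductive elimination joins C1 to C2. The closest known reaction type is the intermolecular Pauson–Khand [2+2+1] cycloaddition of terminal alkynes with ethylene under amine N-oxide promotion. The single ring closed is the five-membered carbocycle of the target, closed by cycloaddition through a cobaltacyclopentene and a final reductive elimination, so no exo or endo mode applies. No stereocentre is formed and 4 is achiral. The step needs only regiocontrol in the alkyne: the carbon bearing CH2OH is the hindered one, so ethylene inserts at the terminal carbon and the substituent ends up next to the carbonyl group, while ethylene is symmetric and raises no regiochemical question. The ethylene pressure should hold back alkyne trimerisation and decomplexation.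

Step 2
Reactants: 4 2-(hydroxymethyl)cyclopent-2-en-1-one
Product: 5 5-oxocyclopent-1-ene-1-carbaldehyde
Conditions: DMP (1.1 equiv), CH2Cl2, 0 °C; cold filtration through a short silica pad, solution used at once
Reagents that add atoms: none
Why: Dess–Martin oxidation of a primary allylic alcohol runs under neutral, non-aqueous conditions, stops at the aldehyde and brings in no nucleophile that could attack the doubly activated C2=C3 bond; no stereocentre is involved.

Step 3
Reactants: 6 allyl tert-butyl ether; 7 geranyl bromide
Product: 9 (1Z,5E)-1-tert-butoxy-6,10-dimethylundeca-1,5,9-triene, via (Z)-3-tert-butoxyallyllithium 8 (not isolated)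
Conditions: 6, s-BuLi (1.05 equiv), THF, −78 °C; then 7, −78 °C to 0 °C
Reagents that add atoms: none
Why: This is the gamma-alkylation of a metalated allyl ether (homoenolate equivalent): lithium stays chelated by the ether oxygen, which locks the allyl anion cis, and SN2 attack of its oxygen-remote terminus on the primary allylic bromide should give the enol ether as the Z isomer while the E double bond of 7 is untouched.

Step 4
Reactants: 5 5-oxocyclopent-1-ene-1-carbaldehyde; 9 (1Z,5E)-1-tert-butoxy-6,10-dimethylundeca-1,5,9-triene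
Product: 10 (3R,4R,4aS)-3-tert-butoxy-4-[(3E)-4,8-dimethylnona-3,7-dien-1-yl]-4,4a,5,6-tetrahydrocyclopenta[c]pyran-7(3H)-one
Conditions: 5 (1.3 equiv), CrCl(C27H29NO2) (10 mol %; trivalent chromium, ligand = dianion of cis-1-{[3-(1-adamantyl)-2-hydroxy-5-methylbenzylidene]amino}indan-2-ol, its enantiomer chosen to give 10), 4 Å MS, CH2Cl2, −30 °C
Reagents that add atoms: none
Why: In this inverse-electron-demand hetero-Diels–Alder reaction only the exocyclic formyl group can be s-cis to C2=C3 (the ring ketone is locked s-trans and merely lowers the LUMO), the Z-enol ether adds suprafacially through the alkoxy-endo transition state so that H-3, H-4 and H-4a come out all cis (this fixes C1' relative to C3), and the chiral chromium Lewis acid on the formyl oxygen shields one face so that bonding at the Re face of C3 gives the 4R,4aS series.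

Step 5
Reactants: 10 bicyclic alkoxymethylene ketone
Product: 12 (3R,4R,4aS)-3-tert-butoxy-4-[(3E)-4,8-dimethylnona-3,7-dien-1-yl]-7-(hydroxymethyl)-3,4,4a,5,6,7-hexahydrocyclopenta[c]pyran-7-ol (C7 epimers), via beta-hydroxysilane 11 (not isolated)
Conditions: ClMgCH2SiMe2(Oi-Pr) (from ClCH2SiMe2(Oi-Pr), Mg, THF), THF, −20 °C to 0 °C; aq. NH4Cl/NH3 work-up; crude product, 30% H2O2, KF, KHCO3, THF/MeOH, rt
Reagents that add atoms: [(isopropoxydimethylsilyl)methyl]magnesium chloride CC(C)O[Si](C)(C)C[Mg]Cl; hydrogen peroxide OO
Why: 1,2-Addition of a hydroxymethyl anion equivalent (silylmethyl Grignard reagent) to the carbonyl group of an alkoxymethylene ketone, followed by Tamao oxidation of the C–Si bond, gives the 1,2-diol under basic conditions throughout, and the new carbinol centre C7 may form as an epimer mixture because it becomes sp2 in step 7.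

Step 6
Reactants: 12 diol
Product: 13 [(3R,4R,4aS)-3-tert-butoxy-4-[(3E)-4,8-dimethylnona-3,7-dien-1-yl]-7-hydroxy-3,4,4a,5,6,7-hexahydrocyclopenta[c]pyran-7-yl]methyl acetate (C7 epimers)
Conditions: Ac2O (1.1 equiv), pyridine, CH2Cl2, 0 °C
Reagents that add atoms: acetic anhydride CC(=O)OC(C)=O
Why: In this base-mediated O-acylation the primary hydroxyl reacts far faster than the hindered tertiary allylic one, and capping it before any acid is applied keeps this oxygen from closing onto the formyl carbon later (furan formation).

Step 7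
Reactants: 13 hydroxy acetate
Product: 15 [(3S)-2-formyl-3-[(2R,5E)-6,10-dimethyl-1-oxoundeca-5,9-dien-2-yl]cyclopent-1-en-1-yl]methyl acetate (target), via bicyclic lactol 14 (not isolated)
Conditions: PPTS (cat.), acetone/H2O (9:1), 0 °C to rt
Reagents that add atoms: water O
Why: In this acid-induced 1,3-carbonyl transposition of the Stork–Danheiser type the enol ether oxygen pushes out the tertiary hydroxyl (C1=C2 forms), water adds to the oxocarbenium carbon to give 14, whose ring opening frees the enal and a tert-butyl hemiacetal that collapses to the second aldehyde, and the mild acid should leave C3, the enolisable C1', the acetate and the trisubstituted alkenes untouched.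

Compound list
1 | prop-2-yn-1-ol | C#CCO | starting material
2 | ethylene | C=C | starting material
3 | hexacarbonyl(μ-prop-2-yn-1-ol)dicobalt | OCC12[CH]3[Co]1(=C=O)(=C=O)(=C=O)[Co]23(=C=O)(=C=O)=C=O | intermediate
4 | 2-(hydroxymethyl)cyclopent-2-en-1-one | O=C1CCC=C1CO | intermediate
5 | 5-oxocyclopent-1-ene-1-carbaldehyde | O=CC1=CCCC1=O | intermediate
6 | allyl tert-butyl ether | C=CCOC(C)(C)C | starting material
7 | geranyl bromide, (2E)-1-bromo-3,7-dimethylocta-2,6-diene | BrC/C=C(\C)CCC=C(C)C | starting material
8 | (Z)-3-tert-butoxyallyllithium | [Li]C/C=C\OC(C)(C)C | intermediate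
9 | (1Z,5E)-1-tert-butoxy-6,10-dimethylundeca-1,5,9-triene | CC(C)(C)O/C=C\CC/C=C(\C)CCC=C(C)C | intermediate
10 | (3R,4R,4aS)-3-tert-butoxy-4-[(3E)-4,8-dimethylnona-3,7-dien-1-yl]-4,4a,5,6-tetrahydrocyclopenta[c]pyran-7(3H)-one | O=C1C2=CO[C@H](OC(C)(C)C)[C@H](CC/C=C(\C)CCC=C(C)C)[C@@H]2CC1 | intermediate
11 | 7-{[dimethyl(propan-2-yloxy)silyl]methyl} carbinol from 10 (C7 epimers) | CC(C)O[Si](C)(C)CC1(O)C2=CO[C@H](OC(C)(C)C)[C@H](CC/C=C(\C)CCC=C(C)C)[C@@H]2CC1 | intermediate
12 | 7-(hydroxymethyl) carbinol, the 1,2-diol (C7 epimers) | OCC1(O)C2=CO[C@H](OC(C)(C)C)[C@H](CC/C=C(\C)CCC=C(C)C)[C@@H]2CC1 | intermediate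
13 | primary acetate of 12 (C7 epimers) | CC(=O)OCC1(O)C2=CO[C@H](OC(C)(C)C)[C@H](CC/C=C(\C)CCC=C(C)C)[C@@H]2CC1 | intermediate
14 | [(3S,4R,4aS)-3-tert-butoxy-1-hydroxy-4-[(3E)-4,8-dimethylnona-3,7-dien-1-yl]-1,3,4,4a,5,6-hexahydrocyclopenta[c]pyran-7-yl]methyl acetate (C1 epimers) | CC(=O)OCC1=C2C(O)O[C@H](OC(C)(C)C)[C@H](CC/C=C(\C)CCC=C(C)C)[C@@H]2CC1 | intermediate
15 | [(3S)-2-formyl-3-[(2R,5E)-6,10-dimethyl-1-oxoundeca-5,9-dien-2-yl]cyclopent-1-en-1-yl]methyl acetate | CC(=O)OCC1=C(C=O)[C@H]([C@H](C=O)CC/C=C(\C)CCC=C(C)C)CC1 | target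

Total step count: 7. Longest linear sequence: 6 steps (1, 2, 4, 5, 6, 7).

Steps most likely to fail

Step 4. Facial and endo selectivity may be eroded by the uncatalysed background cycloaddition of the very electrophilic oxadiene, by binding of chromium to the ring ketone, or by a stepwise addition that loses the Z information. The fallback moves the chirality into the dienophile as a cleavable auxiliary.
- It sets out from 7. Commercial (1R,2S)-2-phenylcyclohexanol (either enantiomer can be bought, and the choice follows the observed face) is O-allylated (NaH, allyl bromide, THF) to its allyl ether F1.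
- F1 is metalated as in step 3 to the allyllithium F2 and alkylated with 7 to the auxiliary-bearing Z-enol ether F3.
- Uncatalysed hetero-Diels–Alder reaction with 5 (CH2Cl2, 0 °C) gives the cycloadduct F4. The adducts from the two faces are diastereomers that can be separated by chromatography, so optical purity no longer rests on a catalyst.
- The chemistry of steps 5 to 7 then leads through the beta-hydroxysilane F5, the diol F6, the acetate F7 and the lactol F8. The last hydrolysis comes back to the route at 15 and releases the auxiliary.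

Step 5. Conjugate addition–elimination at the alkoxymethylene carbon, enolisation of the ketone, or early ionisation of the free diol with closure of the primary oxygen onto the formyl carbon may compete. The fallback never carries a free primary hydroxyl.
- It sets out from 10. Chloromethyllithium, generated from ICH2Cl and MeLi·LiBr in the presence of 10 at −78 °C and quenched cold with AcOH, gives the chlorohydrin F9.
- PPTS in wet acetone performs the same 1,3-transposition to the chloromethyl dialdehyde F10.
- SN2 displacement with KOAc (DMF, rt) comes back to the route at 15.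

Step 2. Oligomerisation or hydration of the doubly activated enal may occur during oxidation, filtration and transfer. The fallback traps the enal as it forms.
- It sets out from 4, which is oxidised with activated MnO2 in CH2Cl2 in the presence of the enol ether F3 of the step 4 fallback, so that 5 never accumulates.
- A Lewis acid catalyst cannot work in this slurry, so stereocontrol comes from the auxiliary. The product is F4, which rejoins the route at 15 by the path described for step 4.

Further compounds
F1 | step 4 | allyl (1R,2S)-2-phenylcyclohexyl ether | C=CCO[C@@H]1CCCC[C@H]1c1ccccc1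
F2 | step 4 | (Z)-3-{[(1R,2S)-2-phenylcyclohexyl]oxy}allyllithium | [Li]C/C=C\O[C@@H]1CCCC[C@H]1c1ccccc1
F3 | step 4 | (1Z,5E)-6,10-dimethyl-1-{[(1R,2S)-2-phenylcyclohexyl]oxy}undeca-1,5,9-triene | CC(C)=CCC/C(C)=C/CC/C=C\O[C@@H]1CCCC[C@H]1c1ccccc1
F4 | step 4 | 3-{[(1R,2S)-2-phenylcyclohexyl]oxy} analogue of 10 | O=C1C2=CO[C@H](O[C@@H]3CCCC[C@H]3c3ccccc3)[C@H](CC/C=C(\C)CCC=C(C)C)[C@@H]2CC1
F5 | step 4 | 3-{[(1R,2S)-2-phenylcyclohexyl]oxy} analogue of 11 | CC(C)O[Si](C)(C)CC1(O)C2=CO[C@H](O[C@@H]3CCCC[C@H]3c3ccccc3)[C@H](CC/C=C(\C)CCC=C(C)C)[C@@H]2CC1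
F6 | step 4 | 3-{[(1R,2S)-2-phenylcyclohexyl]oxy} analogue of 12 | OCC1(O)C2=CO[C@H](O[C@@H]3CCCC[C@H]3c3ccccc3)[C@H](CC/C=C(\C)CCC=C(C)C)[C@@H]2CC1
F7 | step 4 | 3-{[(1R,2S)-2-phenylcyclohexyl]oxy} analogue of 13 | CC(=O)OCC1(O)C2=CO[C@H](O[C@@H]3CCCC[C@H]3c3ccccc3)[C@H](CC/C=C(\C)CCC=C(C)C)[C@@H]2CC1
F8 | step 4 | 3-{[(1R,2S)-2-phenylcyclohexyl]oxy} analogue of 14 | CC(=O)OCC1=C2C(O)O[C@H](O[C@@H]3CCCC[C@H]3c3ccccc3)[C@H](CC/C=C(\C)CCC=C(C)C)[C@@H]2CC1
F9 | step 5 | 7-(chloromethyl) carbinol from 10 (C7 epimers) | ClCC1(O)C2=CO[C@H](OC(C)(C)C)[C@H](CC/C=C(\C)CCC=C(C)C)[C@@H]2CC1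
F10 | step 5 | (5S)-2-(chloromethyl)-5-[(2R,5E)-6,10-dimethyl-1-oxoundeca-5,9-dien-2-yl]cyclopent-1-ene-1-carbaldehyde | ClCC1=C(C=O)[C@H]([C@H](C=O)CC/C=C(\C)CCC=C(C)C)CC1
F0 | step 2 | none | none
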